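Target is what I follow in midnight and spring, two closed, stirred flasks held at constant temperature, where substrate turns into target and target into its isomer.

| setting | Wednesday's | Monday's | midnight | spring |
|---|---|---|---|---|
| substrate | 0.21 M | 0.32 M | 0.23 M | 0.15 M |
| remark | run made earlier | run made earlier |  |  |
| time |  |  | 30 min | 50 min |

| run | time / min | target / % | isomer of the product / % | substrate / % |
|---|---|---|---|---|
| Wednesday's | 2.50 | 76.7 | 20.2 | 3.6 |
| Wednesday's | 8.00 | 56.7 | 45.3 | 0 |
| Wednesday's | 15.0 | 54.0 | 45.9 | 0.4 |
| Wednesday's | 20.0 | 53.6 | 46.4 | 0 |
| Wednesday's | 30.0 | 53.2 | 45.3 | 0 |
| Monday's | 2.50 | 73.6 | 17.4 | 8.5 |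
| Monday's | 8.00 | 59.8 | 40.3 | 1.7 |
| Monday's | 15.0 | 53.9 | 45.9 | 0.7 |
| Monday's | 20.0 | 54.6 | 45.7 | 0 |
| Monday's | 30.0 | 53.8 | 46.6 | 0 |

(each reading ± 1 percentage point)

* which of the two ends with the higher share of target in all that became target or isomer of the product ("neither" if they lie within 2 percentage points) (midnight / spring / neither)
* share of target in all that became target or isomer of the product, midnight
* share of target in all that became target or isomer of the product, spring

- a reading or a percentage of target counts all its forms, free or not

Target's share of target plus isomer falls through the early readings of both earlier runs, so I take Wednesday's reading of 55.6% at 8.00 min as a rough ceiling. To tighten it I work with the fraction left. In Monday's run the share falls from 80.9% to 59.7% between its first two readings.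

The six shares read in the two runs from 15.0 min onward show no trend and average 53.9%. This is my plateau share, the fraction of target plus isomer left as target once the two stop moving.

Between those two Monday readings the excess above the plateau shrinks to 21.5% of itself. Repeated at that pace, my estimate is that 0.0460% of the excess remains at 30 min, and spring runs longer. Two standard errors of the plateau then give an estimated floor of 53.4% and an estimated ceiling of 54.5% for both flasks, assuming spring's lower charge leaves the plateau unchanged. So I expect neither to lead.

The forecast, finding “no measurable dependence on concentration”, says neither, with 54% for midnight (53% to 55%) and 54% for spring (52.7% to 55.5%). Its central values lie inside my bracket.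

The two flasks give neither, with 53.5% for midnight and 53.5% for spring, against my estimated floor of 53.4%.

    substrate → target, rate k1*[substrate]/(1 + ([substrate]/sat1)) (0.120 M, k = 0.0320 /s)
    target ⇌ isomer of the product (K = 0.870, k = 0.00300 /s)
    crystals ⇌ target, rate k3*(cs3 - [target]) while solid is left; crystals form when [target] > cs3 (solubility = 0.190 M, k = 0.0620 /s)

The plateau is thermodynamic control: without the return of isomer to target, midnight's share drops from 53.5% to 0.548%. For the neighbour of midnight charged with 0.92 M, the plateau share of 53.9%, reckoned with the whole charge taken as dissolved, gives 0.496 M of target, more than the solubility 0.19 M. Computed, that flask ends at 82.1%, with crystals at 61.4% of the charge, counted in target.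

The numbers in the tables stem from a simulated flask with made-up constants, and the scatter is random.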